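2.91 min was my starting number. It is the target-time of Sunday's flask: target as a fraction of the charge, summed over the minutes up to 15.0 min. In this flask substrate takes up dissolved gas to give target, substrate also goes to side product, and target turns into isomer of the product.

the same everywhere: gas phase 5.4 mM (held)

| run | substrate | remark | time |
|---|---|---|---|
| Sunday's | 0.088 M | the very flask that is asked about, followed so far |  |
| Monday's | 0.13 M | run made earlier |  |
| flask | 0.088 M |  | 30 min |

| run | time / min | isomer of the product / % | target / % |
|---|---|---|---|
| Sunday's | 2.00 | 1.0 | 5.4 |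
| Sunday's | 4.00 | 2.8 | 10.9 |
| Sunday's | 6.00 | 0.2 | 17.4 |
| Sunday's | 8.00 | 2.8 | 23.6 |
| Sunday's | 10.0 | 4.4 | 26.8 |
| Sunday's | 12.0 | 2.7 | 29.8 |
| Sunday's | 15.0 | 6.0 | 32.0 |
| Monday's | 1.00 | 0 | 2.7 |
| Monday's | 3.00 | 0 | 8.3 |
| Monday's | 6.00 | 1.1 | 15.4 |
| Monday's | 10.0 | 1.7 | 22.4 |
| Monday's | 12.0 | 3.5 | 25.8 |
| Monday's | 15.0 | 4.1 | 28.5 |
| Monday's | 20.0 | 8.0 | 32.8 |

(scatter of a reading: 1 percentage point)

- at the start none of the gas is dissolved
- reactions considered so far: target <-> isomer of the product; substrate + dissolved gas -> target; gas phase <-> dissolved gas; substrate -> side product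

- amount of isomer of the product in percent of the substrate charged, at 1.5 min, 8.0 min and 30 min

I followed one molecule of target. Each minute it had a chance of becoming isomer, so isomer should equal that chance times the target-time, if I neglected any return.

Sunday's last reading put 6.0% of isomer on 2.91 min. Monday's put 8.0% on 4.06 min. Pooled, the isomer chance, isomer made per target-time, read 0.0201 min⁻¹.

Sunday's target first rose by 0.0270 min⁻¹ of the charge per minute. That gave 0.0611% of isomer at 1.5 min. Summing the readings to 8.0 min gave 1.83% there.

For 30 min I first held target at 32.0%, which gave 15.5%. That was the weak link, since target was still rising. Its late rise plus its loss to isomer made a supply of 0.0138 min⁻¹ of the charge, about half the first rate. Letting it halve again brought 14.9% more, so target ended near 37.4%. Averaging target over the second stretch, I committed to 16.3%.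

The forecast gave 0.05%, 1.7% and 12%, reading the chance as 0.017 per minute: “Allowing for some reverse reaction, I expect about 12%, though this is extrapolated.” My number stood higher.

The flask gave 0.0604%, 2.23% and 19.3%. The last of these stood above my number and the forecast's.

    target ⇌ isomer of the product (K = 3.50, k = 4.20 × 10⁻⁴ s⁻¹)
    substrate + dissolved gas → target (k = 0.220 L mol⁻¹ s⁻¹)
    gas phase ⇌ dissolved gas, rate k3*(csat - [dissolved gas]) (kL = 0.0210 s⁻¹)
    substrate → side product (k = 4.70 × 10⁻⁴ s⁻¹)

At 9.16 min this flask made target 4.30 times faster than it used it up. At 30.0 min the 9.0% of substrate left, with a half-life of 11 min by the step to target, fed target at 0.00587 min⁻¹ of the charge; my estimated isomer chance put the loss from 37.1% of target at 0.00746 min⁻¹, and the flask's net loss to isomer, with the return counted, was 0.00797 min⁻¹ of the charge, more than the feed.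

The readings stem from a simulated flask on assumed constants, and the scatter is random.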